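The cyclohexene core (ring carbons C1–C6: C1 = CH–O next to C6, C2=C3 with the hydroxymethyl carbon C7 on C3, C4 and C5 = CH–O, C6 = CH–iPr) is cut between C2/C3 and between C5/C6 into two enals: crotonaldehyde (C7, C3, C4, C5) and 4-methylpent-2-enal (C2, C1, C6, iPr). A proline-mediated formal [3+3] annulation exploits the para disposition of C3 and C6: one operation joins C5 to C6 and C2 to C3 and sets C6. In the resulting dienal the C4=C5 bond (syn-dihydroxylation), the γ-carbon C1 (vinylogous oxidation) and the formyl group (latent CH2OH) deliver all remaining functionality without protecting C7.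

Key step: step 1

Assumption: the route is written for the proline enantiomer that delivers the 4R adduct 3; both enantiomers are equally available.
Remark: C1–C7 in the Why lines are the target positions defined above; systematic names of intermediates carry their own numbering.

Step 1
Reactants: 1 (E)-but-2-enal (crotonaldehyde); 2 (E)-4-methylpent-2-enal
Product: 3 (4R)-4-(propan-2-yl)cyclohexa-1,5-diene-1-carbaldehyde
Conditions: proline (50 mol %, the enantiomer required for 4R), DMF, −10 °C, 1 added slowly to 2 (1.5 equiv), 36 h; 3 kept cold under argon and used at once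
Reagents that add atoms: none
Why: Proline converts 1 into its dienamine, whose γ-carbon (C5) adds to C6 of proline-activated 2; the enal end then re-forms a dienamine whose α-carbon (C3) attacks the liberated aldehyde carbon C2, and loss of water gives the C2=C3 bond (vinylogous Michael addition followed by intramolecular aldol condensation). The closest known reaction type is the amine-catalysed formal [3+3] carbo-annulation of two α,β-unsaturated aldehydes to cyclohexadienecarbaldehydes. The ring is closed in a 6-(enolexo)-exo-trig aldol step, the C7=C3 enamine bond lying outside the new ring. C6 is the only new stereocentre and is set in the Michael step under catalyst control, the proline carboxylic acid steering the acceptor to one face. The step needs cross- over homo-annulation and [3+3] over [4+2] regiochemistry: 1 is the only partner with an unhindered γ-methyl group (the γ-carbon of 2 is a tertiary CH), so 1 should act as donor and 2 as acceptor, and slow addition of 1 at low temperature should keep its self-condensation down.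

Step 2
Reactants: 3 (4R)-4-(propan-2-yl)cyclohexa-1,5-diene-1-carbaldehyde
Product: 4 (4R,5R,6S)-5,6-dihydroxy-4-(propan-2-yl)cyclohex-1-ene-1-carbaldehyde
Conditions: OsO4 (2 mol %), NMO (1.2 equiv), acetone–H2O (4:1), 0 °C
Reagents that add atoms: N-methylmorpholine N-oxide C[N+]1([O-])CCOCC1; water O
Why: Catalytic OsO4/NMO syn-dihydroxylation should take the cis-disubstituted C4=C5 bond, which is more electron-rich than the formyl-bearing C2=C3 bond, on the ring face opposite the adjacent isopropyl group, which sets C4 and C5.

Step 3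
Reactants: 4 (4R,5R,6S)-5,6-dihydroxy-4-(propan-2-yl)cyclohex-1-ene-1-carbaldehyde
Product: 5 (1R,2S,6R)-3-formyl-2-hydroxy-6-(propan-2-yl)cyclohex-3-en-1-yl acetate
Conditions: 2-aminoethyl diphenylborinate (10 mol %), AcCl (1.1 equiv), iPr2NEt (1.2 equiv), MeCN, 0 °C
Reagents that add atoms: acetyl chloride CC(=O)Cl
Why: Borinic-acid-catalysed regioselective monoacylation of a cis-1,2-diol: in the half-chair with the isopropyl group equatorial, the borinate adduct should deliver the acetyl group to the equatorial O5 and not to the pseudoaxial, allylic O4, which is also hydrogen-bonded to the formyl group.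

Step 4
Reactants: 5 (1R,2S,6R)-3-formyl-2-hydroxy-6-(propan-2-yl)cyclohex-3-en-1-yl acetate
Product: 6 6-(propan-2-yl)-2-(triethylsilyloxy)-3-[(triethylsilyloxy)methylidene]cyclohex-4-en-1-yl acetate (ring stereocentres as in 5; E/Z mixture at the enol ether)
Conditions: TESOTf (2.4 equiv), Et3N (4 equiv), CH2Cl2, −78 → 0 °C; filtered through basic Al2O3 (pentane), used crude
Reagents that add atoms: triethylsilyl trifluoromethanesulfonate CC[Si](CC)(CC)OS(=O)(=O)C(F)(F)F
Why: O-Silylation of O4 and soft enolisation: the silyl-activated enal is deprotonated by Et3N at its only γ-position (C1) to give the extended silyl dienol ether, the O4 silyl ether being a poor leaving group that should resist vinylogous β-elimination, and no stereocentre is touched.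

Step 5
Reactants: 6 6-(propan-2-yl)-2-(triethylsilyloxy)-3-[(triethylsilyloxy)methylidene]cyclohex-4-en-1-yl acetate
Product: 8 (1R,2S,5S,6S)-3-formyl-2,5-dihydroxy-6-(propan-2-yl)cyclohex-3-en-1-yl acetate, via vinyl epoxide 7 (not isolated)
Conditions: DMDO (1.05 equiv), acetone–CH2Cl2, −78 → −30 °C; volatiles removed cold; then HF·pyridine, THF, 0 °C
Reagents that add atoms: dimethyldioxirane CC1(C)OO1
Why: Vinylogous Rubottom oxidation: DMDO should epoxidise the terminal C1=C2 bond of the silyloxydiene (the enol ether carbon C3 is fully substituted) with axial delivery at C1, anti to the pseudoaxial C6–H and to the pseudoaxial O4 silyl ether, so that O1 ends up cis to the isopropyl group and trans to O5, and HF·pyridine then collapses the epoxide to the γ-hydroxy enal and removes both silyl groups.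

Step 6
Reactants: 8 (1R,2S,5S,6S)-3-formyl-2,5-dihydroxy-6-(propan-2-yl)cyclohex-3-en-1-yl acetate
Product: 9 (1S,4S,5R,6S)-5-(acetyloxy)-3-formyl-6-(propan-2-yl)cyclohex-2-ene-1,4-diyl bis[(2E)-2-methylbut-2-enoate]
Conditions: tigloyl chloride (3 equiv), pyridine, DMAP (20 mol %), CH2Cl2, 0 °C → rt
Reagents that add atoms: (E)-2-methylbut-2-enoyl chloride (tigloyl chloride) C/C=C(\C)C(=O)Cl
Why: DMAP-catalysed acylation of the two remaining secondary hydroxyl groups (O1 and O4) with retention, pyridine as the only base avoiding the vinylketene pathway that would deconjugate the tigloyl unit.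

Step 7
Reactants: 9 (1S,4S,5R,6S)-5-(acetyloxy)-3-formyl-6-(propan-2-yl)cyclohex-2-ene-1,4-diyl bis[(2E)-2-methylbut-2-enoate]
Product: 10 (1S,4S,5R,6S)-5-(acetyloxy)-3-(hydroxymethyl)-6-(propan-2-yl)cyclohex-2-ene-1,4-diyl bis[(2E)-2-methylbut-2-enoate] (CNP0169590.1)
Conditions: NaBH4 (1.0 equiv), CeCl3·7H2O (1.1 equiv), MeOH, −78 °C; AcOH quench at −78 °C
Reagents that add atoms: none
Why: Luche reduction: CeCl3-activated NaBH4 should reduce the enal 1,2 at −78 °C and leave the three esters untouched, and the acidic quench before warming suppresses O4→O7 acyl migration.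

Compound list
1 | (E)-but-2-enal (crotonaldehyde) | C/C=C/C=O | starting material
2 | (E)-4-methylpent-2-enal | CC(C)/C=C/C=O | starting material
3 | (4R)-4-(propan-2-yl)cyclohexa-1,5-diene-1-carbaldehyde | C1C=C(C=O)C=C[C@H]1C(C)C | intermediate
4 | (4R,5R,6S)-5,6-dihydroxy-4-(propan-2-yl)cyclohex-1-ene-1-carbaldehyde (cis-diol on the face opposite iPr) | C1C=C(C=O)[C@H](O)[C@H](O)[C@H]1C(C)C | intermediate
5 | (1R,2S,6R)-3-formyl-2-hydroxy-6-(propan-2-yl)cyclohex-3-en-1-yl acetate (O5 acetate, O4 free) | C1C=C(C=O)[C@H](O)[C@H](OC(C)=O)[C@H]1C(C)C | intermediate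
6 | 6-(propan-2-yl)-2-(triethylsilyloxy)-3-[(triethylsilyloxy)methylidene]cyclohex-4-en-1-yl acetate (ring stereocentres as in 5; E/Z mixture at the enol ether) | C1=CC(=CO[Si](CC)(CC)CC)[C@H](O[Si](CC)(CC)CC)[C@H](OC(C)=O)[C@H]1C(C)C | intermediate
7 | vinyl epoxide of 6 (C1–C2 oxirane on the face of the isopropyl group; both silyl groups retained) | O1[C@H]2[C@@H]1C(=CO[Si](CC)(CC)CC)[C@H](O[Si](CC)(CC)CC)[C@H](OC(C)=O)[C@H]2C(C)C | intermediate
8 | (1R,2S,5S,6S)-3-formyl-2,5-dihydroxy-6-(propan-2-yl)cyclohex-3-en-1-yl acetate (O1–H cis to iPr) | O[C@H]1C=C(C=O)[C@H](O)[C@H](OC(C)=O)[C@H]1C(C)C | intermediate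
9 | (1S,4S,5R,6S)-5-(acetyloxy)-3-formyl-6-(propan-2-yl)cyclohex-2-ene-1,4-diyl bis[(2E)-2-methylbut-2-enoate] | C/C=C(\C)C(=O)O[C@H]1C=C(C=O)[C@H](OC(=O)/C(C)=C/C)[C@H](OC(C)=O)[C@H]1C(C)C | intermediate
10 | (1S,4S,5R,6S)-5-(acetyloxy)-3-(hydroxymethyl)-6-(propan-2-yl)cyclohex-2-ene-1,4-diyl bis[(2E)-2-methylbut-2-enoate] (CNP0169590.1) | C/C=C(\C)C(=O)O[C@H]1C=C(CO)[C@H](OC(=O)/C(C)=C/C)[C@H](OC(C)=O)[C@H]1C(C)C | target

Total step count: 7. Longest linear sequence: 7 steps (both starting materials enter in step 1).

Steps most likely to fail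

1. Step 1. Self-annulation of 1, the competing [4+2]-type ring closure (aldehyde carbon of 1 built into the ring) or weak facial discrimination in the Michael event may erode the cross-[3+3] adduct, and 3 may aromatise on standing. Fallback, from 1 and 2, returning at 3: 1 is converted with TMSCl, Et3N and ZnCl2 into (E)-1-(trimethylsilyloxy)buta-1,3-diene F1. A chiral imidazolidinone salt ((2R,5R)-5-benzyl-2-tert-butyl-3-methylimidazolidin-4-one·2,4-dinitrobenzoic acid, or its enantiomer as required for 5R) catalyses the γ-selective Mukaiyama–Michael addition of F1 to 2 and should give (2E,5R)-5-(propan-2-yl)hept-2-enedial F2, so that the C5–C6 bond and the C6 stereocentre are set without homo-coupling. Pyrrolidinium acetate then closes the C2=C3 bond by the same intramolecular dienamine aldol condensation to give 3.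

2. Step 5. Oxygen may be delivered to the lower face of the C1=C2 bond (low or reversed facial selectivity), which would give the C1 epimer. Fallback, from 6, returning at 9: if DMDO adds mainly to the lower face, the diastereomeric vinyl epoxide F3 forms and, after buffered aqueous work-up (pH 7, no fluoride), collapses to the C1-epimeric γ-hydroxy enal F4, which keeps its O4 silyl ether. Mitsunobu esterification of F4 (tiglic acid, PPh3, DIAD, toluene) installs the C1 tiglate with inversion to give the O4-silylated C1 tiglate F5. HF·pyridine frees O4 to give the hydroxy ester F6, and tigloyl chloride/pyridine/DMAP then gives 9.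

3. Step 3. Acyl transfer may go to O4 instead of O5, or the acetyl group may shuttle between the cis-oxygens, giving a mixture of monoacetates. Fallback, from 4, returning at 5: kinetic catalyst control is replaced by thermodynamic control. 4 and trimethyl orthoacetate (PPTS cat., CH2Cl2) give the cyclic orthoacetate F7; brief hydrolysis in aqueous acetic acid opens it to the pseudoaxial O4 acetate F8 (axial-ester rule); catalytic DBU in toluene then lets the acetyl group migrate across the cis-diol to the equatorial O5, the expected thermodynamic site, giving 5.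

Further compounds
F1 | step 1 | (E)-1-(trimethylsilyloxy)buta-1,3-diene | C=C/C=C/O[Si](C)(C)C
F2 | step 1 | (2E,5R)-5-(propan-2-yl)hept-2-enedial | O=C/C=C/C[C@H](CC=O)C(C)C
F3 | step 5 | diastereomeric vinyl epoxide of 6 (oxirane on the face opposite the isopropyl group) | O1[C@@H]2[C@H]1C(=CO[Si](CC)(CC)CC)[C@H](O[Si](CC)(CC)CC)[C@H](OC(C)=O)[C@H]2C(C)C
F4 | step 5 | C1-epimeric γ-hydroxy enal, O4 triethylsilyl ether, O5 acetate | O[C@@H]1C=C(C=O)[C@H](O[Si](CC)(CC)CC)[C@H](OC(C)=O)[C@H]1C(C)C
F5 | step 5 | O4-silylated C1 tiglate (C1 configuration of the target), O5 acetate | C/C=C(\C)C(=O)O[C@H]1C=C(C=O)[C@H](O[Si](CC)(CC)CC)[C@H](OC(C)=O)[C@H]1C(C)C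
F6 | step 5 | hydroxy ester: C1 tiglate, O4–H, O5 acetate, formyl on C3 | C/C=C(\C)C(=O)O[C@H]1C=C(C=O)[C@H](O)[C@H](OC(C)=O)[C@H]1C(C)C
F7 | step 3 | cyclic orthoacetate of 4 (2-methoxy-2-methyl-1,3-dioxolane across O4/O5, epimers at the orthoester carbon) | C1C=C(C=O)[C@@H]2OC(C)(OC)O[C@@H]2[C@H]1C(C)C
F8 | step 3 | O4 acetate regioisomer of 5 (O5 free) | C1C=C(C=O)[C@H](OC(C)=O)[C@H](O)[C@H]1C(C)C
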